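The tetronic ring is numbered O1–C2(=O)–C3=C4(OH)–C5 and the side chain C1'(=O) to C16'. The enolised array O=C1'–C3=C4–OH, half in the chain and half in the ring, is an isoxazole with its N–O bond opened and N exchanged for O. C3 is also the nucleophilic beta-carbon of a butenolide that carries a donor at C4.
Cuts, in order: C1'–C3 together with a temporary O–C4 bond (nitrile oxide (3+2) cycloaddition to a 4-pyrrolidino butenolide); then C4–N; then C3=C4 and O1–C2 of the butenolide (Ph3P=C=C=O plus an alpha-hydroxy ester); in the chain, C12'–C13' and C1'–N.
Forward: a five-carbon and a twelve-carbon piece are coupled and capped as a nitroalkane, and the butenolide ring is built from a serine-derived hydroxy ester. The key step fuses a temporary isoxazole ring onto C3–C4 and so joins chain and ring as a neutral, non-chelating mask of the tricarbonyl.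
Hydrogenolysis (N–O and O-benzyl) and hydrolysis of the vinylogous amide then remove every helper atom.
Stereochemistry: C14' (S) is bought with (S)-1-bromo-2-methylbutane. C5 (S) comes from O-benzyl-L-serine by diazotisation with retention. No later step touches either centre.

Key step: step 7

Assumption: the target is a set of rapidly interconverting enol tautomers of a 3-acylfuran-2,4-dione, and the 4-hydroxy form of the given SMILES is drawn throughout. The side chain is read as (S)-14-methylhexadecanoyl, with twelve CH2 groups between C1' and C14'.

Step 1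
Reactants: 1 (S)-1-bromo-2-methylbutane; 2 1,12-dibromododecane
Product: 4 (S)-1-bromo-14-methylhexadecane, via Grignard reagent 3 (not isolated)
Conditions: Mg, THF, 40 °C; then 3 added slowly to 2 (3 equiv), Li2CuCl4 (cat.), THF, −10 °C → rt
Reagents that add atoms: magnesium, [Mg] (kept only in 3)
Why: Copper-catalysed Kochi-type cross-coupling of a primary alkyl Grignard reagent with a primary alkyl bromide forms C12'–C13'; slow addition of 3 to an excess of the symmetrical dibromide 2 should hold the reaction at the first substitution, and the stereocentre, which lies beta to magnesium, takes no part.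

Step 2
Reactants: 4 (S)-1-bromo-14-methylhexadecane
Product: 5 (S)-14-methyl-1-nitrohexadecane
Conditions: AgNO2, Et2O, 0 °C → rt, dark
Reagents that add atoms: silver nitrite, [Ag+].[O-]N=O
Why: Victor Meyer reaction: silver-assisted SN2 displacement of a primary bromide by the ambident nitrite ion in ether should favour attack through nitrogen, so that the nitroalkane is the main product and the minor nitrite ester is removed by chromatography.

Step 3
Reactants: 6 O-benzyl-L-serine
Product: 7 (S)-3-(benzyloxy)-2-hydroxypropanoic acid
Conditions: NaNO2, 1 M H2SO4 (aq), 0 °C → rt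
Reagents that add atoms: water, O
Why: Diazotisation–hydrolysis of an alpha-amino acid proceeds with net retention, because the neighbouring carboxylate expels N2 with inversion and water then displaces the carboxylate oxygen with a second inversion, so the S centre of serine becomes C5 of the target unchanged.

Step 4
Reactants: 7 (S)-3-(benzyloxy)-2-hydroxypropanoic acid
Product: 8 methyl (S)-3-(benzyloxy)-2-hydroxypropanoate
Conditions: MeOH, H2SO4 (cat.), reflux
Reagents that add atoms: methanol, CO
Why: Fischer esterification in a large excess of methanol; the benzyl ether and the secondary alcohol are inert and the stereocentre is not enolised under acid catalysis.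

Step 5
Reactants: 8 methyl (S)-3-(benzyloxy)-2-hydroxypropanoate; 9 (triphenylphosphoranylidene)ketene
Product: 11 (S)-5-[(benzyloxy)methyl]-4-methoxyfuran-2(5H)-one, via ester ylide 10 (not isolated)
Conditions: toluene, reflux
Reagents that add atoms: none
Why: Domino addition–intramolecular Wittig olefination: the hydroxy group of 8 adds across the C=C bond of the cumulated ylide 9 to give the stabilised ester ylide 10, whose carbanion carbon (future C3) olefinates the adjacent methyl ester carbonyl (future C4) in a five-membered ring closure under neutral conditions, so the oxygen-bearing stereocentre should not be epimerised.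

Step 6
Reactants: 11 (S)-5-[(benzyloxy)methyl]-4-methoxyfuran-2(5H)-one
Product: 12 (R)-5-[(benzyloxy)methyl]-4-(pyrrolidin-1-yl)furan-2(5H)-one
Conditions: pyrrolidine (3 equiv), MeOH, 50 °C
Reagents that add atoms: pyrrolidine, C1CCNC1
Why: Conjugate addition–elimination at C4 of a vinylogous carbonate (aminolysis of an alkyl tetronate to a tetronamide): pyrrolidine adds to C4, methoxide leaves, and the more strongly conjugated vinylogous carbamate is the thermodynamic sink; the spatial arrangement at C5 is unchanged and the descriptor becomes R only because nitrogen at C4 lowers the CIP rank of that branch.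

Step 7
Reactants: 5 (S)-14-methyl-1-nitrohexadecane; 12 (R)-5-[(benzyloxy)methyl]-4-(pyrrolidin-1-yl)furan-2(5H)-one
Product: 15 (S)-6-[(benzyloxy)methyl]-3-[(S)-13-methylpentadecyl]furo[3,4-d]isoxazol-4(6H)-one, via nitrile oxide 13 (not isolated), via aminoisoxazoline 14 (not isolated)
Conditions: 5 (1.3 equiv), Et3N, CHCl3, 0 °C; POCl3 added slowly; → rt; wash with cold 1 M HCl
Reagents that add atoms: none
Why: POCl3/Et3N dehydrates the primary nitroalkane 5 through its O-phosphorylated nitronate to nitrile oxide 13, which adds across the C3=C4 double bond of the vinylogous carbamate 12 in a Huisgen (3+2) cycloaddition that forms C1'–C3 and the temporary O–C4 bond in one suprafacial, asynchronous event. The closest known reaction type is the cycloaddition–elimination of aliphatic nitrile oxides, generated in situ, with beta-pyrrolidino enoates, which gives 3,5-disubstituted isoxazole-4-carboxylates as single regioisomers. The one ring closed is the five-membered isoxazoline of 14, closed by cycloaddition rather than by an ionic exo or endo cyclisation and therefore cis-fused to the lactone; loss of pyrrolidine from the aminal carbon C4, helped by the acidic C3–H, then aromatises it to the isoxazole of 15. The two new ring-fusion stereocentres of 14 are set by suprafacial addition on the face anti to the C5 benzyloxymethyl group, but both are erased on aromatisation, so facial selectivity has no bearing on the outcome, and C5 itself is not acidic enough to be deprotonated by Et3N. The selectivity needed is regiochemical and carbon-versus-oxygen chemoselectivity: the pyrrolidine nitrogen at C4 puts the largest HOMO coefficient on C3, which pairs with the electrophilic carbon of the dipole, so carbon–carbon bond formation at C3 is enforced where direct acylation of a tetronate would begin at oxygen. Dimerisation of 13 is held back by the slow addition of POCl3 (low stationary concentration), and released pyrrolidine, the stronger base, is held as its hydrochloride by the triethylammonium chloride present.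

Step 8
Reactants: 15 (S)-6-[(benzyloxy)methyl]-3-[(S)-13-methylpentadecyl]furo[3,4-d]isoxazol-4(6H)-one
Product: 16 (5S)-3-[(1E,14S)-1-amino-14-methylhexadecylidene]-5-(hydroxymethyl)furan-2,4(3H,5H)-dione
Conditions: H2 (1 atm), Pd/C, EtOH–THF, rt
Reagents that add atoms: none
Why: Catalytic hydrogenolysis: H2 on palladium cleaves the weak N–O bond of the isoxazole to the hydrogen-bonded vinylogous amide and removes the benzyl ether in the same operation, while the tetrasubstituted push–pull C=C bond, the lactone and both stereocentres should be inert.

Step 9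
Reactants: 16 (5S)-3-[(1E,14S)-1-amino-14-methylhexadecylidene]-5-(hydroxymethyl)furan-2,4(3H,5H)-dione
Product: 17 (S)-4-hydroxy-5-(hydroxymethyl)-3-[(S)-14-methylhexadecanoyl]furan-2(5H)-one
Conditions: 2 M HCl (aq), THF, 60 °C
Reagents that add atoms: water, O
Why: Acid hydrolysis of a vinylogous amide: protonation turns C1' into an iminium-type carbon, water adds there and ammonia leaves irreversibly as NH4Cl, which uncovers the enolised tricarbonyl; C5 should keep its configuration because C4 stays enolised towards C3 and not towards C5.

Compound list
1 | (S)-1-bromo-2-methylbutane | CC[C@H](C)CBr | starting material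
2 | 1,12-dibromododecane | BrCCCCCCCCCCCCBr | starting material
3 | (S)-2-methylbutylmagnesium bromide | CC[C@H](C)C[Mg]Br | intermediate
4 | (S)-1-bromo-14-methylhexadecane | CC[C@H](C)CCCCCCCCCCCCCBr | intermediate
5 | (S)-14-methyl-1-nitrohexadecane | CC[C@H](C)CCCCCCCCCCCCC[N+](=O)[O-] | intermediate
6 | O-benzyl-L-serine | N[C@@H](COCc1ccccc1)C(=O)O | starting material
7 | (S)-3-(benzyloxy)-2-hydroxypropanoic acid | O[C@@H](COCc1ccccc1)C(=O)O | intermediate
8 | methyl (S)-3-(benzyloxy)-2-hydroxypropanoate | O[C@@H](COCc1ccccc1)C(=O)OC | intermediate
9 | (triphenylphosphoranylidene)ketene | O=C=C=P(c1ccccc1)(c1ccccc1)c1ccccc1 | starting material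
10 | methyl (S)-3-(benzyloxy)-2-{[(triphenylphosphoranylidene)acetyl]oxy}propanoate | COC(=O)[C@H](COCc1ccccc1)OC(=O)C=P(c1ccccc1)(c1ccccc1)c1ccccc1 | intermediate
11 | (S)-5-[(benzyloxy)methyl]-4-methoxyfuran-2(5H)-one | COC1=CC(=O)O[C@H]1COCc2ccccc2 | intermediate
12 | (R)-5-[(benzyloxy)methyl]-4-(pyrrolidin-1-yl)furan-2(5H)-one (same spatial arrangement at C5 as in 11) | O=C1C=C(N2CCCC2)[C@H](COCc3ccccc3)O1 | intermediate
13 | (S)-14-methylhexadecanenitrile oxide | CC[C@H](C)CCCCCCCCCCCCC#[N+][O-] | intermediate
14 | (3aS,6S,6aR)-6-[(benzyloxy)methyl]-3-[(S)-13-methylpentadecyl]-6a-(pyrrolidin-1-yl)-3a,6a-dihydrofuro[3,4-d]isoxazol-4(6H)-one (cis-fused, new bonds anti to the benzyloxymethyl group) | CC[C@H](C)CCCCCCCCCCCCC1=NO[C@]2(N3CCCC3)[C@H]1C(=O)O[C@H]2COCc4ccccc4 | intermediate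
15 | (S)-6-[(benzyloxy)methyl]-3-[(S)-13-methylpentadecyl]furo[3,4-d]isoxazol-4(6H)-one | CC[C@H](C)CCCCCCCCCCCCc1noc2c1C(=O)O[C@H]2COCc3ccccc3 | intermediate
16 | (5S)-3-[(1E,14S)-1-amino-14-methylhexadecylidene]-5-(hydroxymethyl)furan-2,4(3H,5H)-dione (E form drawn, NH2 hydrogen-bonded to the C4 carbonyl; the E and Z forms interconvert about the push–pull bond) | CC[C@H](C)CCCCCCCCCCCC/C(N)=C1/C(=O)[C@H](CO)OC1=O | intermediate
17 | (S)-4-hydroxy-5-(hydroxymethyl)-3-[(S)-14-methylhexadecanoyl]furan-2(5H)-one | CC[C@H](C)CCCCCCCCCCCCC(=O)C1=C(O)[C@H](CO)OC1=O | target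

Total step count: 9.
Longest linear sequence: 7 steps (6 → 7 → 8 → 11 → 12 → 15 → 16 → 17). The chain branch (1 → 4 → 5) joins at step 7.

Steps most likely to fail

Step 7. Self-dimerisation of the aliphatic nitrile oxide, and its capture by liberated amine, may outrun cycloaddition to the conjugatively stabilised, trisubstituted C3=C4 bond. The fallback sets out from 5 and 8 and comes back at 17. It makes the C1'–C3 bond on Meldrum's acid and closes the ring last. Nitroalkane 5 is oxidised as its potassium nitronate (KOH, then KMnO4, aq. t-BuOH, 0 °C) to (S)-14-methylhexadecanoic acid F1. DCC/DMAP coupling with Meldrum's acid in CH2Cl2 gives the acyl Meldrum's acid F2. Heating F2 with hydroxy ester 8 in toluene, with loss of acetone and CO2, gives the beta-keto ester F3. Bu4NF in THF brings about Lacey–Dieckmann cyclisation to the O-benzyl 3-acyltetronic acid F4. H2, Pd/C in EtOAc then removes the benzyl group to give 17.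

Step 9. Hydrolysis may stall because of the push–pull stabilisation and internal hydrogen bond of the primary vinylogous amide, and forcing acid may bring retro-Claisen loss of the acyl chain. The fallback sets out from 15 and comes back at 17. It turns nitrogen into a carbamate leaving group before hydrolysis. Mo(CO)6 in MeCN–H2O at reflux cleaves only the N–O bond and gives the O-benzyl vinylogous amide F5. Boc2O and DMAP in MeCN give the N-Boc vinylogous imide F6. LiOH in THF–H2O at 0 °C displaces tert-butyl carbamate from C1' by addition–elimination and, after acidification, gives the O-benzyl 3-acyltetronic acid F4. H2, Pd/C then gives 17.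

Step 6. Addition–elimination at the hindered C4 may be sluggish. Aminolysis of the lactone carbonyl may compete, and long heating with the amine may slowly erode the configuration at C5. The fallback sets out from 8 and comes back at 12. It reaches the enaminolactone by condensation with a free tetronic acid, whose anion is configurationally safe. Ac2O and pyridine give the acetate F7. LiN(SiMe3)2 (2.2 equiv) in THF at −78 °C brings about Dieckmann cyclisation to the 5-substituted tetronic acid F8. Pyrrolidine in toluene with azeotropic removal of water (AcOH cat.) then gives 12.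

Further compounds
F1 | step 7 | (S)-14-methylhexadecanoic acid | CC[C@H](C)CCCCCCCCCCCCC(=O)O
F2 | step 7 | 5-[(S)-1-hydroxy-14-methylhexadecylidene]-2,2-dimethyl-1,3-dioxane-4,6-dione | CC[C@H](C)CCCCCCCCCCCCC(O)=C1C(=O)OC(C)(C)OC1=O
F3 | step 7 | methyl (S)-3-(benzyloxy)-2-{[(S)-16-methyl-3-oxooctadecanoyl]oxy}propanoate | CC[C@H](C)CCCCCCCCCCCCC(=O)CC(=O)O[C@@H](COCc1ccccc1)C(=O)OC
F4 | step 7 | (S)-5-[(benzyloxy)methyl]-4-hydroxy-3-[(S)-14-methylhexadecanoyl]furan-2(5H)-one | CC[C@H](C)CCCCCCCCCCCCC(=O)C1=C(O)[C@H](COCc2ccccc2)OC1=O
F5 | step 9 | (5S)-3-[(1E,14S)-1-amino-14-methylhexadecylidene]-5-[(benzyloxy)methyl]furan-2,4(3H,5H)-dione | CC[C@H](C)CCCCCCCCCCCC/C(N)=C1/C(=O)[C@H](COCc2ccccc2)OC1=O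
F6 | step 9 | tert-butyl {(1E,14S)-1-[(5S)-5-[(benzyloxy)methyl]-2,4-dioxodihydrofuran-3(2H)-ylidene]-14-methylhexadecyl}carbamate | CC[C@H](C)CCCCCCCCCCCC/C(NC(=O)OC(C)(C)C)=C1/C(=O)[C@H](COCc2ccccc2)OC1=O
F7 | step 6 | methyl (S)-2-acetoxy-3-(benzyloxy)propanoate | CC(=O)O[C@@H](COCc1ccccc1)C(=O)OC
F8 | step 6 | (S)-5-[(benzyloxy)methyl]-4-hydroxyfuran-2(5H)-one | O=C1C=C(O)[C@H](COCc2ccccc2)O1
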